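Count halvings.

| setting | east | flask |
|---|---|---|
| substrate | 0.050 M | 0.050 M |
| partner | 0.090 M (in portions, 4) | 0.0900 M (in portions, 4) |
| free catalyst | 1.2 mM | 1.2 mM |
| remark | the very flask that is asked about, followed so far; portions every 2.5 min | the portions of partner follow each other after 2.5 min, the first at the start |
| time |  | 12 h |

east run (percent of the substrate charged)

| time / h | product / % | substrate / % | open intermediate / % |
|---|---|---|---|
| 0.500 | 5.1 | 86.8 | 7.3 |
| 1.00 | 9.7 | 81.3 | 9.2 |
| 2.50 | 14.2 | 76.3 | 10.6 |
| 6.00 | 14.3 | 74.8 | 9.4 |

(readings scatter by 0.3 percentage points)

* where most of what was charged as substrate, at 12 h is found (substrate / open intermediate / product)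
* the largest share itself, whichever of these holds it, in percent of the substrate charged

- the earlier runs were read with a standard deviation of 0.3 percentage points
- a reading or a percentage of product counts all its forms, free or not

The last portion of partner goes in at 7.50 min, much earlier than the first reading, so I set the dosing aside. The product share climbs to 14.2 % and reads 14.3 % at 6.00 h, but substrate still reads 74.8 %, so lack of substrate does not stop it. I take the free catalyst to be dying. The gap to the plateau, read between the first two readings, has a half-life of 0.500 h. From 6.00 h to 12 h that makes 12.0 half-lives, so I expect the plateau to stand.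

The free catalyst is charged at a load of 2.40 % of the substrate. So I carry the turnover number, the plateau share of product divided by that load, which reads 5.96. For this flask I commit to substrate at about 74.8 %. The forecast says substrate at 74 %, a little lower than mine, on the grounds of “the catalyst dying or being tied up”.

substrate holds the most in this flask, 74.7 %, with product at 15.3 %, or 6.38 turnovers, and spent catalyst at >99.9 % of the catalyst charged.

    crystals ⇌ product, rate k1*(cs1 - [product]) while solid is left; crystals form when [product] > cs1 (solubility = 24.0 mM, k = 0.0170 s⁻¹)
    substrate + free catalyst ⇌ free catalyst + open intermediate (K = 5.19, k = 0.0995 M⁻¹ s⁻¹)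
    free catalyst → spent catalyst (k = 4.02 × 10⁻⁴ s⁻¹)
    partner + catalyst intermediate → free catalyst + product (k = 0.194 M⁻¹ s⁻¹)
    free catalyst + open intermediate ⇌ catalyst intermediate (K = 46.0 M⁻¹, k = 11.7 M⁻¹ s⁻¹)

The neighbour flask is charged with a load of 9.60 %, and nothing else changes. The carried turnover number gives it a product share of 57.2 %. The neighbour flask ends with product in the lead at 61.4 %, substrate at 31.6 %, and crystals, counted within the product, at 13.4 %.

Readings and results are simulated for substances that don't exist; the scatter is artificial.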